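Retrosynthesis: the side chain is cut at C3–C(=O) (aldol, then oxidation; Z-alkene from an alkyne) and at C3–O (enolate hydroxylation); then C1–C2 is cut, which opens ring C1–C2–C3–C5–C9 to a monocyclic 2-isobutyrylcyclohexanone enol carrying an N-sulfonyl ynamide (C3≡C2) on C5.
That precursor is cut at C1–C(isobutyryl), C8–CH3, C5–C3 and C5–prenyl back to (S)-3-methyl-4-prenylcyclohex-2-enone, and this to 5-methylhex-4-enal plus methyl vinyl ketone.
Enabling feature: C1 bears no hydrogen and sits between the C2 and C9 ketones, the isobutyryl carbonyl and the gem-dimethyl C8, so C1–C2 cannot come from a reversible ester condensation; but C2 is joined to C5 through C3 and lies 1,3 to C1 across C9, so a cationic ketene-equivalent C2 on an axial C5 arm sits over the enol π-lobe of C1 and closes the five-membered ring of the bicyclo[3.2.1]octane.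
Forward: the six-membered ring (C1, C8, C7, C6, C5, C9) is built first by organocatalytic Michael addition and aldol condensation and then substituted; the five-membered ring (C1, C2, C3, C5, C9) is closed second by acid-catalysed ynamide-to-keteniminium C-acylation; C3 is oxygenated and acylated last.
Stereochemistry: C7 from the prolinol-ether-catalysed Michael addition; C5 from hydroxymethylation of a dienolate anti to the C7 prenyl group; C1 is dictated by the bridge; C3 from exo-face aldol of the silyloxy enolate; the Z-alkene from poisoned-palladium semi-hydrogenation.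

Key step: step 12

Remark on labels: C1 = bridgehead with isobutyryl, C2 = ring ketone, C3 = carbinol carbon, C5 = bridgehead with prenyl, C6 = CH2, C7 = CH–prenyl, C8 = CMe2, C9 = bridging ketone (there is no C4); the same labels are used for the corresponding atoms of monocyclic intermediates. Prenyl = 3-methylbut-2-en-1-yl; exo = the face of the C2–C3 bridge turned toward C9, endo = the face turned toward the C6–C7–C8 bridge.
Assumption: 5-methylhex-4-enal and 2-methyl-2-(trimethylsilyloxy)but-3-yne are taken as purchasable; each is otherwise one routine step from 2-methylbut-3-en-2-ol (vinyl ether Claisen rearrangement) or 2-methylbut-3-yn-2-ol (silylation).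

Step 1
Reactants: 1 5-methylhex-4-enal; 2 but-3-en-2-one (methyl vinyl ketone)
Product: 3 (2S)-2-(3-methylbut-2-en-1-yl)-5-oxohexanal
Conditions: (S)-2-[diphenyl(trimethylsilyloxy)methyl]pyrrolidine (5 mol%), ethyl 3,4-dihydroxybenzoate (20 mol%), neat, 4 °C
Reagents that add atoms: none
Why: Enamine-catalysed Michael addition, in which the E-enamine of 1 is shielded on one face by the diphenyl(silyloxy)methyl group of the (S)-catalyst so that the enone is attacked from the open face and the future C7 stereocentre should form with S configuration in high enantiomeric excess.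

Step 2
Reactants: 3 (2S)-2-(3-methylbut-2-en-1-yl)-5-oxohexanal
Product: 5 (4S)-4-(3-methylbut-2-en-1-yl)cyclohex-2-en-1-one, via cyclic aldol 4 (not isolated)
Conditions: 0.1 M aq. KOH, n-Bu4NOH (cat.), Et2O/THF, reflux
Reagents that add atoms: none
Why: Intramolecular aldol condensation (Robinson-type ring closure) in which the methyl-ketone enolate adds to the aldehyde and aldol 4 dehydrates by E1cB, the mild two-phase hydroxide conditions being chosen so that ring closure outruns enolisation of the aldehyde and the stereocentre is kept.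

Step 3
Reactants: 5 (4S)-4-(3-methylbut-2-en-1-yl)cyclohex-2-en-1-one
Product: 6 trimethyl{[(4S)-3-methyl-4-(3-methylbut-2-en-1-yl)cyclohex-1-en-1-yl]oxy}silane (both C3 epimers)
Conditions: MeMgBr, CuBr·SMe2 (5 mol%), Me3SiCl, HMPA, THF, −78 °C; Et3N quench
Reagents that add atoms: methylmagnesium bromide `C[Mg]Br`; chlorotrimethylsilane `C[Si](C)(C)Cl`
Why: Copper-catalysed conjugate addition with in situ O-silylation, in which methyl transfer to the unsubstituted β-carbon is fast at −78 °C and the enolate is trapped regiospecifically, the new methyl-bearing centre (anti to the prenyl group in the main isomer) being erased in step 4.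

Step 4
Reactants: 6 trimethyl{[(4S)-3-methyl-4-(3-methylbut-2-en-1-yl)cyclohex-1-en-1-yl]oxy}silane
Product: 7 (4S)-3-methyl-4-(3-methylbut-2-en-1-yl)cyclohex-2-en-1-one
Conditions: Pd(OAc)2 (1.05 equiv), MeCN, rt
Reagents that add atoms: none
Why: Saegusa–Ito oxidation, in which divalent palladium palladates the α-carbon of the silyl enol ether and β-hydride elimination from the methyl-bearing carbon returns the conjugated enone, now β-methylated, without touching the prenyl-bearing stereocentre.

Step 5
Reactants: 7 (4S)-3-methyl-4-(3-methylbut-2-en-1-yl)cyclohex-2-en-1-one; 8 prenyl bromide (1-bromo-3-methylbut-2-ene)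
Product: 10 3-methyl-4,6-diprenylcyclohex-2-en-1-one (C4 as in 7; both C6 epimers), via lithium dienolate 9 (not isolated)
Conditions: LiN(i-Pr)2 (LDA), THF, −78 °C; then 8, −78 → −20 °C
Reagents that add atoms: none
Why: Kinetic α′-deprotonation to the cross-conjugated lithium dienolate followed by SN2 enolate alkylation with the allylic bromide, the configuration at the new centre being irrelevant because it is planarised again in step 6.

Step 6
Reactants: 10 3-methyl-4,6-diprenylcyclohex-2-en-1-one
Product: 12 6-(hydroxymethyl)-3-methyl-4,6-diprenylcyclohex-2-en-1-one (hydroxymethyl trans to the 4-prenyl group), via lithium dienolate 11 (not isolated)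
Conditions: LiN(i-Pr)2, THF, −78 °C; then CH2O (gas from cracked paraformaldehyde), −78 °C; aq. NH4Cl
Reagents that add atoms: formaldehyde `C=O`
Why: Aldol addition of the fully substituted lithium dienolate to monomeric formaldehyde, in which allylic 1,2-strain with the ring methyl keeps the C7 prenyl group pseudoaxial so that the electrophile should add to the opposite face and the hydroxymethyl carbon (future C3) is set trans to the C7 prenyl group at the quaternary C5.

Step 7
Reactants: 12 6-(hydroxymethyl)-3-methyl-4,6-diprenylcyclohex-2-en-1-one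
Product: 13 4-methyl-2-oxo-1,5-diprenylcyclohex-3-ene-1-carbaldehyde (formyl trans to the 5-prenyl group)
Conditions: Dess–Martin periodinane, NaHCO3, CH2Cl2, 0 °C → rt
Reagents that add atoms: none
Why: Dess–Martin oxidation of the neopentyl primary alcohol under buffered neutral conditions, which avoid retro-aldol loss of formaldehyde and leave the non-enolisable β-keto aldehyde intact.

Step 8
Reactants: 13 4-methyl-2-oxo-1,5-diprenylcyclohex-3-ene-1-carbaldehyde
Product: 14 6-(2,2-dibromoethenyl)-3-methyl-4,6-diprenylcyclohex-2-en-1-one (dibromoethenyl trans to the 4-prenyl group)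
Conditions: CBr4, PPh3, CH2Cl2, 0 °C
Reagents that add atoms: carbon tetrabromide `BrC(Br)(Br)Br`
Why: Ramirez dibromo-olefination (first stage of the Corey–Fuchs sequence), in which the non-basic ylide Ph3P=CBr2 undergoes a Wittig reaction with the aldehyde only, the hindered enone carbonyl being unreactive.

Step 9
Reactants: 14 6-(2,2-dibromoethenyl)-3-methyl-4,6-diprenylcyclohex-2-en-1-one; 15 N-methyl-p-toluenesulfonamide
Product: 16 N,4-dimethyl-N-[(4-methyl-2-oxo-1,5-diprenylcyclohex-3-en-1-yl)ethynyl]benzenesulfonamide (ynamide carbon trans to the 5-prenyl group)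
Conditions: CuI (12 mol%), N,N′-dimethylethylenediamine (18 mol%), Cs2CO3, 1,4-dioxane, 60 °C
Reagents that add atoms: none
Why: Copper-catalysed amidative coupling of a 1,1-dibromoalkene (Ullmann–Goldberg-type vinylic C–N coupling at the bromide trans to the quaternary carbon followed by carbonate-induced anti-dehydrobromination), a direct and precedented entry to N-sulfonyl ynamides that needs no free terminal alkyne.

Step 10
Reactants: 16 N,4-dimethyl-N-[(4-methyl-2-oxo-1,5-diprenylcyclohex-3-en-1-yl)ethynyl]benzenesulfonamide; 17 isobutyraldehyde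
Product: 19 N-{[3-(1-hydroxy-2-methylpropyl)-4,4-dimethyl-2-oxo-1,5-diprenylcyclohexyl]ethynyl}-N,4-dimethylbenzenesulfonamide (mixture at C1 and the carbinol carbon), via magnesium enolate 18 (not isolated)
Conditions: MeMgBr, CuBr·SMe2 (20 mol%), THF, −40 → −20 °C; then 17, −78 °C; aq. NH4Cl
Reagents that add atoms: methylmagnesium bromide `C[Mg]Br`
Why: Copper-catalysed conjugate addition followed by aldol addition of the regiodefined magnesium enolate, in which the methyl group completes the C8 gem-dimethyl unit and C1 is hydroxyalkylated, while carbometalation of the ynamide is not expected in THF at low temperature because its β-carbon (C3) is neopentyl, and both new stereocentres are removed in steps 11 and 12.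

Step 11
Reactants: 19 N-{[3-(1-hydroxy-2-methylpropyl)-4,4-dimethyl-2-oxo-1,5-diprenylcyclohexyl]ethynyl}-N,4-dimethylbenzenesulfonamide
Product: 20 N-{[2-hydroxy-4,4-dimethyl-3-(2-methylpropanoyl)-1,5-diprenylcyclohex-2-en-1-yl]ethynyl}-N,4-dimethylbenzenesulfonamide (1,3-diketone drawn as its ring enol)
Conditions: Dess–Martin periodinane, NaHCO3, CH2Cl2, 0 °C
Reagents that add atoms: none
Why: Dess–Martin oxidation of the β-hydroxy ketone to the 1,3-diketone, which rests as its hydrogen-bonded enol, in a bicarbonate-buffered medium that is not acidic enough to protonate the ynamide.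

Step 12
Reactants: 20 N-{[2-hydroxy-4,4-dimethyl-3-(2-methylpropanoyl)-1,5-diprenylcyclohex-2-en-1-yl]ethynyl}-N,4-dimethylbenzenesulfonamide
Product: 22 N,4-dimethyl-N-[8,8-dimethyl-1-(2-methylpropanoyl)-9-oxo-5,7-diprenylbicyclo[3.2.1]oct-2-en-2-yl]benzenesulfonamide (target labels), via keteniminium ion 21 (not isolated)
Conditions: Tf2NH (10 mol%), dry CH2Cl2, −40 → 0 °C; then Et3N
Reagents that add atoms: none
Why: Proposed new method: Tf2NH protonates the ynamide at C3 to give keteniminium ion 21, whose electrophilic C2 is attacked by the enol carbon C1 of the hydrogen-bonded 1,3-diketone; this forms C1–C2, delivers the neutral ene-sulfonamide directly and releases the proton from the carbonyl oxygen, so the acid turns over and the product, which has no path back to a keteniminium ion, does not revert. The closest known reaction types are Brønsted-acid keteniminium cyclisations of ynamides onto arenes and alkenes, C-acylation of enols by ketenes and gold-catalysed Conia-ene carbocyclisations of 1,3-dicarbonyl compounds onto alkynes. The ring C1–C2–C3–C5–C9 closes 5-endo-dig with respect to the ynamide (C2=C3 ends inside the ring) and enol-exo with respect to the isobutyryl enol, which is feasible because C5, C3 and C2 of the cumulene are coplanar and the C=N π* lobe at C2 points back along that plane toward C1. The new quaternary centre C1 can only be bridged to C5 on the face that carries the axial C5 side arm, so its configuration follows from C5 (step 6) and through it from C7. The step needs C-attack by C1 in preference to O-attack by the C9 oxygen and to capture by the geminal prenyl alkene: in the chair with both prenyl groups equatorial the side arm is axial, 1,3-diaxial to the π-lobe of C1 and out of reach of the in-plane lone pairs on O9, the enol carbon is far more nucleophilic than a trisubstituted alkene, and a ketene N,O-acetal from O-attack would re-ionise under the acid and drain to the irreversible C-acylation product.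

Step 13
Reactants: 22 N,4-dimethyl-N-[8,8-dimethyl-1-(2-methylpropanoyl)-9-oxo-5,7-diprenylbicyclo[3.2.1]oct-2-en-2-yl]benzenesulfonamide
Product: 23 8,8-dimethyl-1-(2-methylpropanoyl)-5,7-diprenylbicyclo[3.2.1]octane-2,9-dione (target labels)
Conditions: 2 M aq. HCl/THF (1:4), 40 °C
Reagents that add atoms: water `O`
Why: Acid hydrolysis of the ene-sulfonamide, in which protonation at C3 gives an N-sulfonyliminium ion, water adds at C2 and the sulfonamide is expelled to unveil the C2 ketone, nothing being able to epimerise because C1 and C5 carry no hydrogen.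

Step 14
Reactants: 23 8,8-dimethyl-1-(2-methylpropanoyl)-5,7-diprenylbicyclo[3.2.1]octane-2,9-dione
Product: 25 exo-3-hydroxy-8,8-dimethyl-1-(2-methylpropanoyl)-5,7-diprenylbicyclo[3.2.1]octane-2,9-dione, via potassium enolate 24 (not isolated)
Conditions: KN(SiMe3)2, THF, −78 °C; then 2-(phenylsulfonyl)-3-phenyloxaziridine, −78 °C; AcOH quench
Reagents that add atoms: 2-(phenylsulfonyl)-3-phenyloxaziridine `O=S(=O)(c1ccccc1)N1OC1c1ccccc1`
Why: Enolate hydroxylation with an N-sulfonyloxaziridine, in which the exo C3–H is the most accessible acidic hydrogen and the oxidant approaches the exo face (syn to the C9 bridge, away from the C6–C7–C8 bridge) to give the exo alcohol, whose configuration is reset in step 17.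

Step 15
Reactants: 25 exo-3-hydroxy-8,8-dimethyl-1-(2-methylpropanoyl)-5,7-diprenylbicyclo[3.2.1]octane-2,9-dione
Product: 26 8,8-dimethyl-1-(2-methylpropanoyl)-5,7-diprenyl-exo-3-(triethylsilyloxy)bicyclo[3.2.1]octane-2,9-dione
Conditions: Et3SiOTf, 2,6-lutidine, CH2Cl2, −78 → 0 °C
Reagents that add atoms: triethylsilyl trifluoromethanesulfonate `CC[Si](CC)(CC)OS(=O)(=O)C(F)(F)F`
Why: Silyl ether formation from the secondary α-hydroxy ketone with a silyl triflate and a hindered pyridine base, which is fast at low temperature and does not enolise the ketones.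

Step 16
Reactants: 27 2-methyl-2-(trimethylsilyloxy)but-3-yne
Product: 29 4-methyl-4-(trimethylsilyloxy)pent-2-ynal, via lithium acetylide 28 (not isolated)
Conditions: n-BuLi, THF, −78 °C; then DMF, −78 → 0 °C; inverse quench into aq. KH2PO4
Reagents that add atoms: N,N-dimethylformamide `CN(C)C=O`
Why: Formylation of a lithium acetylide with DMF (Bouveault-type), the buffered inverse quench releasing the ynal without conjugate addition of dimethylamine or loss of the tertiary silyl ether.

Step 17
Reactants: 26 8,8-dimethyl-1-(2-methylpropanoyl)-5,7-diprenyl-exo-3-(triethylsilyloxy)bicyclo[3.2.1]octane-2,9-dione; 29 4-methyl-4-(trimethylsilyloxy)pent-2-ynal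
Product: 31 3-exo-[1-hydroxy-4-methyl-4-(trimethylsilyloxy)pent-2-yn-1-yl]-3-endo-(triethylsilyloxy) derivative of 23 (carbinol epimers), via lithium enolate 30 (not isolated)
Conditions: LiN(i-Pr)2, THF, −78 → −40 °C; then 29, −78 °C; AcOH quench at −78 °C
Reagents that add atoms: none
Why: Lithium aldol addition, in which deprotonation of the remaining endo C3–H gives the C2 enolate bearing the silyloxy group, which is planar at C3 and should add to the ynal from the open exo face so that the new C–C bond is exo and the oxygen endo as in the target, the carbinol centre being oxidised away in step 18.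

Step 18
Reactants: 31 3-exo-[1-hydroxy-4-methyl-4-(trimethylsilyloxy)pent-2-yn-1-yl]-3-endo-(triethylsilyloxy) derivative of 23
Product: 32 3-exo-[4-methyl-4-(trimethylsilyloxy)pent-2-ynoyl]-3-endo-(triethylsilyloxy) derivative of 23
Conditions: Dess–Martin periodinane, NaHCO3, CH2Cl2, 0 °C
Reagents that add atoms: none
Why: Dess–Martin oxidation of the hindered propargylic alcohol to the ynone under buffered conditions, which removes the retro-aldol liability of the β-hydroxy ketone.

Step 19
Reactants: 32 3-exo-[4-methyl-4-(trimethylsilyloxy)pent-2-ynoyl]-3-endo-(triethylsilyloxy) derivative of 23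
Product: 33 3-exo-[(2Z)-4-methyl-4-(trimethylsilyloxy)pent-2-enoyl]-3-endo-(triethylsilyloxy) derivative of 23
Conditions: H2 (1 atm), Pd/CaCO3 poisoned with Pb(OAc)2 (Lindlar catalyst), quinoline, EtOAc, 0 °C
Reagents that add atoms: none
Why: Lindlar semi-hydrogenation, in which syn addition of hydrogen on the lead- and quinoline-poisoned palladium surface gives the Z-enone and stops there while the trisubstituted prenyl alkenes are not reduced.

Step 20
Reactants: 33 3-exo-[(2Z)-4-methyl-4-(trimethylsilyloxy)pent-2-enoyl]-3-endo-(triethylsilyloxy) derivative of 23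
Product: 34 CNP0190794.1
Conditions: HF·pyridine, pyridine, THF, 0 °C → rt
Reagents that add atoms: none
Why: Fluoride-mediated desilylation with buffered HF·pyridine, which should remove both silyl ethers under weakly acidic and non-nucleophilic conditions that avoid retro-Claisen or retro-aldol cleavage of the polyketone and Z/E isomerisation.

Compound list
1 | 5-methylhex-4-enal | `CC(C)=CCCC=O` | starting material
2 | but-3-en-2-one (methyl vinyl ketone) | `CC(=O)C=C` | starting material
3 | (2S)-2-(3-methylbut-2-en-1-yl)-5-oxohexanal | `O=C[C@H](CC=C(C)C)CCC(C)=O` | intermediate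
4 | (4S)-3-hydroxy-4-(3-methylbut-2-en-1-yl)cyclohexan-1-one, cyclic aldol, C3 epimers (not isolated) | `O=C1CC(O)[C@H](CC=C(C)C)CC1` | intermediate
5 | (4S)-4-(3-methylbut-2-en-1-yl)cyclohex-2-en-1-one | `O=C1C=C[C@H](CC=C(C)C)CC1` | intermediate
6 | trimethyl{[(4S)-3-methyl-4-(3-methylbut-2-en-1-yl)cyclohex-1-en-1-yl]oxy}silane, C3 epimers | `C[Si](C)(C)OC1=CC(C)[C@H](CC=C(C)C)CC1` | intermediate
7 | (4S)-3-methyl-4-(3-methylbut-2-en-1-yl)cyclohex-2-en-1-one (C9 ketone, C8 methyl, C7 prenyl in target labels) | `O=C1C=C(C)[C@H](CC=C(C)C)CC1` | intermediate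
8 | prenyl bromide (1-bromo-3-methylbut-2-ene) | `CC(C)=CCBr` | starting material
9 | lithium cross-conjugated dienolate of 7 (not isolated) | `[Li+].[O-]C1=CC[C@@H](CC=C(C)C)C(C)=C1` | intermediate
10 | 3-methyl-4,6-bis(3-methylbut-2-en-1-yl)cyclohex-2-en-1-one, C4 as in 7, both C6 epimers | `O=C1C=C(C)[C@H](CC=C(C)C)CC1CC=C(C)C` | intermediate
11 | lithium cross-conjugated dienolate of 10 (not isolated) | `[Li+].[O-]C1=C(CC=C(C)C)C[C@@H](CC=C(C)C)C(C)=C1` | intermediate
12 | 6-(hydroxymethyl)-3-methyl-4,6-bis(3-methylbut-2-en-1-yl)cyclohex-2-en-1-one; hydroxymethyl trans to the 4-prenyl group (prenyl groups cis) | `CC(C)=CC[C@@H]1C[C@](CO)(CC=C(C)C)C(=O)C=C1C` | intermediate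
13 | 4-methyl-2-oxo-1,5-bis(3-methylbut-2-en-1-yl)cyclohex-3-ene-1-carbaldehyde; formyl trans to the 5-prenyl group | `CC(C)=CC[C@@H]1C[C@](C=O)(CC=C(C)C)C(=O)C=C1C` | intermediate
14 | 6-(2,2-dibromoethenyl)-3-methyl-4,6-bis(3-methylbut-2-en-1-yl)cyclohex-2-en-1-one; dibromoethenyl trans to the 4-prenyl group | `CC(C)=CC[C@@H]1C[C@](C=C(Br)Br)(CC=C(C)C)C(=O)C=C1C` | intermediate
15 | N-methyl-p-toluenesulfonamide | `CNS(=O)(=O)c1ccc(C)cc1` | starting material
16 | N,4-dimethyl-N-{[4-methyl-2-oxo-1,5-bis(3-methylbut-2-en-1-yl)cyclohex-3-en-1-yl]ethynyl}benzenesulfonamide; ynamide carbon trans to the 5-prenyl group | `CC(C)=CC[C@@H]1C[C@](C#CN(C)S(=O)(=O)c2ccc(C)cc2)(CC=C(C)C)C(=O)C=C1C` | intermediate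
17 | isobutyraldehyde | `CC(C)C=O` | starting material
18 | bromomagnesium enolate (O–C9=C1) of the C8-methylated ketone (not isolated) | `CC(C)=CC[C@@H]1C[C@](C#CN(C)S(=O)(=O)c2ccc(C)cc2)(CC=C(C)C)C(O[Mg]Br)=CC1(C)C` | intermediate
19 | N-{[3-(1-hydroxy-2-methylpropyl)-4,4-dimethyl-2-oxo-1,5-bis(3-methylbut-2-en-1-yl)cyclohexyl]ethynyl}-N,4-dimethylbenzenesulfonamide; mixture at C1 and the carbinol carbon | `CC(C)=CC[C@@H]1C[C@](C#CN(C)S(=O)(=O)c2ccc(C)cc2)(CC=C(C)C)C(=O)C(C(O)C(C)C)C1(C)C` | intermediate
20 | N-{[2-hydroxy-4,4-dimethyl-3-(2-methylpropanoyl)-1,5-bis(3-methylbut-2-en-1-yl)cyclohex-2-en-1-yl]ethynyl}-N,4-dimethylbenzenesulfonamide (ring-enol tautomer of the 1,3-diketone; precursor of the key step) | `CC(C)=CC[C@@H]1C[C@](C#CN(C)S(=O)(=O)c2ccc(C)cc2)(CC=C(C)C)C(O)=C(C(=O)C(C)C)C1(C)C` | intermediate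
21 | keteniminium bis(trifluoromethanesulfonyl)imide from C3-protonation of 20 (not isolated) | `CC(C)=CC[C@@H]1C[C@](C=C=[N+](C)S(=O)(=O)c2ccc(C)cc2)(CC=C(C)C)C(O)=C(C(=O)C(C)C)C1(C)C.O=S(=O)([N-]S(=O)(=O)C(F)(F)F)C(F)(F)F` | intermediate
22 | N,4-dimethyl-N-[8,8-dimethyl-1-(2-methylpropanoyl)-9-oxo-5,7-diprenylbicyclo[3.2.1]oct-2-en-2-yl]benzenesulfonamide (target labels; C7 prenyl equatorial on the six-membered ring; product of the key step) | `CC(C)=CC[C@@H]1C[C@]2(CC=C(C)C)C(=O)[C@@](C(=O)C(C)C)(C(N(C)S(=O)(=O)c3ccc(C)cc3)=C2)C1(C)C` | intermediate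
23 | 8,8-dimethyl-1-(2-methylpropanoyl)-5,7-diprenylbicyclo[3.2.1]octane-2,9-dione (target labels) | `CC(C)=CC[C@@H]1C[C@]2(CC=C(C)C)C(=O)[C@@](C(=O)C(C)C)(C(=O)C2)C1(C)C` | intermediate
24 | potassium C2 enolate (C2=C3) of 23 (not isolated) | `[K+].CC(C)=CC[C@@H]1C[C@]2(CC=C(C)C)C(=O)[C@@](C(=O)C(C)C)(C([O-])=C2)C1(C)C` | intermediate
25 | exo-3-hydroxy derivative of 23 (OH on the C9 side) | `CC(C)=CC[C@@H]1C[C@]2(CC=C(C)C)C(=O)[C@@](C(=O)C(C)C)(C(=O)[C@H]2O)C1(C)C` | intermediate
26 | exo-3-(triethylsilyloxy) derivative of 23 | `CC(C)=CC[C@@H]1C[C@]2(CC=C(C)C)C(=O)[C@@](C(=O)C(C)C)(C(=O)[C@H]2O[Si](CC)(CC)CC)C1(C)C` | intermediate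
27 | 2-methyl-2-(trimethylsilyloxy)but-3-yne | `C#CC(C)(C)O[Si](C)(C)C` | starting material
28 | lithium acetylide of 27 (not isolated) | `[Li]C#CC(C)(C)O[Si](C)(C)C` | intermediate
29 | 4-methyl-4-(trimethylsilyloxy)pent-2-ynal | `O=CC#CC(C)(C)O[Si](C)(C)C` | intermediate
30 | lithium C2 enolate of 26, C2=C3 bearing the triethylsilyloxy group (not isolated) | `[Li+].CC(C)=CC[C@@H]1C[C@]2(CC=C(C)C)C(=O)[C@@](C(=O)C(C)C)(C([O-])=C2O[Si](CC)(CC)CC)C1(C)C` | intermediate
31 | 3-exo-[1-hydroxy-4-methyl-4-(trimethylsilyloxy)pent-2-yn-1-yl]-3-endo-(triethylsilyloxy) derivative of 23; carbinol epimers | `CC(C)=CC[C@@H]1C[C@]2(CC=C(C)C)C(=O)[C@@](C(=O)C(C)C)(C(=O)[C@@]2(O[Si](CC)(CC)CC)C(O)C#CC(C)(C)O[Si](C)(C)C)C1(C)C` | intermediate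
32 | 3-exo-[4-methyl-4-(trimethylsilyloxy)pent-2-ynoyl]-3-endo-(triethylsilyloxy) derivative of 23 | `CC(C)=CC[C@@H]1C[C@]2(CC=C(C)C)C(=O)[C@@](C(=O)C(C)C)(C(=O)[C@@]2(O[Si](CC)(CC)CC)C(=O)C#CC(C)(C)O[Si](C)(C)C)C1(C)C` | intermediate
33 | 3-exo-[(2Z)-4-methyl-4-(trimethylsilyloxy)pent-2-enoyl]-3-endo-(triethylsilyloxy) derivative of 23 | `CC(C)=CC[C@@H]1C[C@]2(CC=C(C)C)C(=O)[C@@](C(=O)C(C)C)(C(=O)[C@@]2(O[Si](CC)(CC)CC)C(=O)/C=C\C(C)(C)O[Si](C)(C)C)C1(C)C` | intermediate
34 | CNP0190794.1: (1R,3S,5S,7R)-3-hydroxy-3-[(2Z)-4-hydroxy-4-methylpent-2-enoyl]-8,8-dimethyl-1-(2-methylpropanoyl)-5,7-diprenylbicyclo[3.2.1]octane-2,9-dione (target labels) | `CC(C)=CC[C@@H]1C[C@]2(CC=C(C)C)C(=O)[C@@](C(=O)C(C)C)(C(=O)[C@@]2(O)C(=O)/C=C\C(C)(C)O)C1(C)C` | target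

Total step count: 20. Longest linear sequence: 19 (steps 1–15 and 17–20; step 16 is a one-step side branch).

Steps most likely to fail

1. Step 12 (proposed new method). What may go wrong: capture of the keteniminium ion by the C9 enol oxygen or by the geminal C5 prenyl alkene instead of by C1, or acid-induced cyclisation of a prenyl group before the ynamide is consumed. Fallback with known chemistry, setting out from 20 and returning at 23: the ynamide is hydrated with aqueous acid (p-TsOH·H2O, wet MeCN, 0 °C, water in large excess so that it outcompetes the internal nucleophiles) to the N-acyl sulfonamide, N-methyl-N-tosyl-2-[2-hydroxy-4,4-dimethyl-3-(2-methylpropanoyl)-1,5-diprenylcyclohex-2-en-1-yl]acetamide F1. Soft enolisation of this amide with MgBr2·OEt2 and i-Pr2NEt in CH2Cl2 then lets the magnesium-chelated diketonate be C-acylated at C1 by the tethered N-acyl sulfonamide, an activated acyl donor whose sulfonamide leaving group does not add back, so the Claisen-type ring closure is irreversible. This should give triketone 23 directly, by-passing 22, and the route continues with step 14.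

2. Step 17. What may go wrong: slow removal of the hindered endo C3–H by the amide base, competing deprotonation of the isobutyryl methine, O-to-O silyl transfer within the enolate, or fragmentation and retro-aldol of the lithium aldolate. Fallback, setting out from 26 and returning at 31: soft enolisation (Me3SiOTf, Et3N, CH2Cl2, 0 °C), which does not depend on a bulky base reaching the endo hydrogen, should give the mixed enediol bis-silyl ether (C2–OSiMe3, C3–OSiEt3) F2. Anhydrous fluoride (tetrabutylammonium difluorotriphenylsilicate, THF, −78 °C) in the presence of ynal 29 then cleaves only the trimethylsilyl enol ether and triggers a fluoride-mediated Mukaiyama-type aldol on the exo face; protic quench returns aldol 31.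

3. Step 10. What may go wrong: sluggish methyl transfer to the hindered β-carbon C8, which lets 1,2-addition or attack of the organometallic on the ynamide compete, and incomplete aldol capture of the magnesium enolate. Fallback, setting out from 16 and returning at 19: the two bond formations are separated. Me2CuLi with Me3SiCl in THF at −78 °C, conditions under which alkynes are not carbometalated, should give the isolable trimethylsilyl enol ether of the C8-methylated ketone F3. Its fluoride-triggered aldol reaction with isobutyraldehyde 17 (tetrabutylammonium difluorotriphenylsilicate, THF, −78 → −40 °C, protic work-up) returns aldol 19 without exposing the ynamide to a basic organometallic at higher temperature.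

Further compounds
F1 | step 12 | N-methyl-N-tosyl-2-[2-hydroxy-4,4-dimethyl-3-(2-methylpropanoyl)-1,5-diprenylcyclohex-2-en-1-yl]acetamide (hydrated ynamide; side arm trans to the 5-prenyl group) | `CC(C)=CC[C@@H]1C[C@](CC(=O)N(C)S(=O)(=O)c2ccc(C)cc2)(CC=C(C)C)C(O)=C(C(=O)C(C)C)C1(C)C`
F2 | step 17 | mixed enediol bis-silyl ether of 26 (C2–OSiMe3, C3–OSiEt3, C2=C3) | `CC(C)=CC[C@@H]1C[C@]2(CC=C(C)C)C(=O)[C@@](C(=O)C(C)C)(C(O[Si](C)(C)C)=C2O[Si](CC)(CC)CC)C1(C)C`
F3 | step 10 | trimethylsilyl enol ether (Me3SiO–C9=C1) of the C8-methylated ynamide ketone | `CC(C)=CC[C@@H]1C[C@](C#CN(C)S(=O)(=O)c2ccc(C)cc2)(CC=C(C)C)C(O[Si](C)(C)C)=CC1(C)C`
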